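**Retrosynthetic overview**
1. The target is disconnected at the C2 ester (Yamaguchi coupling with a chiral-pool acrylic acid) and at the two 1,1-disubstituted alkenes (C11=C13 by α-methylenation, C4=C14 by ketone methylenation), leading back to a trans-fused decalin β-hydroxy ketone.
2. Ring A is a masked 3-hydroxycyclohexanone: the C2–O bond and C4 (future C=CH2, then a C=O) flank the ring methylene C3. Ring A is therefore the one-carbon ring-expansion product of a cyclopentane-fused cyclopropanol (carbinol C4, bridgehead C2, cyclopropane CH2 = C3), formed by oxidative cleavage of the C2–C4 bond with O2 capture at C2.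
3. The cyclopropanol (five-membered ring C4–C4a–C8a–C1–C2 plus C3) comes from an intramolecular Kulinkovich reaction between a methyl ester on C4a and a vinyl group (C2=C3) on C1.
4. Ring B comes from a catalytic asymmetric Diels–Alder reaction of a 1,3-diene (C6=C7–C8=C8a) with an acrylate (C4a, C5), and C4a is then equilibrated to trans. C1 is set earlier by rhodium-catalysed conjugate addition of the dienylboronate to 5,6-dihydro-2H-pyran-2-one.
5. Order of ring formation: ring B (Diels–Alder), then the cyclopropane-fused five-membered carbocycle (Kulinkovich), then ring A (ring expansion of that carbocycle).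

Key step: step 10

Remark: atoms carry the decalin numbering of the target (C1 acrylic-acid carbon, C2 acyloxy carbon, C4 methylidene carbon, C4a/C8a ring fusion, C7 hydroxymethyl carbon, C11–C13 acrylic unit, C15 the CH2OH carbon; ring A = C1–C4, C4a, C8a; ring B = C4a–C8a), and the sense of induction in steps 3 and 7 is taken from the accepted models for these catalysts.

**Step 1**
Reactants: 1 2-bromoprop-2-en-1-ol
Product: 2 [(2-bromoprop-2-en-1-yl)oxy](tert-butyl)dimethylsilane
Conditions: TBSCl, imidazole, DMF, 0 → 20 °C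
Reagents that add atoms: tert-butyl(chloro)dimethylsilane, CC(C)(C)[Si](C)(C)Cl
Why: Imidazole-promoted silylation of the primary allylic alcohol masks the future C15 hydroxyl for the whole route; no stereocenter is formed.

**Step 2**
Reactants: 2 [(2-bromoprop-2-en-1-yl)oxy](tert-butyl)dimethylsilane; 3 (E)-1,2-bis(4,4,5,5-tetramethyl-1,3,2-dioxaborolan-2-yl)ethene (2 equiv)
Product: 4 tert-butyl(dimethyl){[(3E)-2-methylidene-4-(4,4,5,5-tetramethyl-1,3,2-dioxaborolan-2-yl)but-3-en-1-yl]oxy}silane
Conditions: Pd(PPh3)4 (5 mol %), K3PO4, dioxane/H2O, 50 °C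
Reagents that add atoms: none
Why: Suzuki–Miyaura coupling (zerovalent palladium cycle) of the alkenyl bromide with one boryl terminus of the excess diborylethene proceeds with retention of the E geometry and keeps the second C–B bond for step 3.

**Step 3**
Reactants: 4 dienylboronate; 5 5,6-dihydro-2H-pyran-2-one
Product: 6 (4S)-4-[(1E)-3-({[tert-butyl(dimethyl)silyl]oxy}methyl)buta-1,3-dien-1-yl]oxan-2-one
Conditions: [Rh(OH)(cod)]2 (2.5 mol %), (S)-BINAP (6 mol %), dioxane/H2O (10:1), 40 °C
Reagents that add atoms: none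
Why: Hayashi–Miyaura asymmetric 1,4-addition of the alkenylboronate to the unsaturated δ-lactone, in which the (S)-BINAP–rhodium alkenyl species selects the enoate face and so sets C1 (lactone C4, S) in the sense established for aryl and alkenyl boron reagents with this lactone.

**Step 4**
Reactants: 6 lactone
Product: 7 (3R,4E)-6-({[tert-butyl(dimethyl)silyl]oxy}methyl)-3-[2-(phenylselanyl)ethyl]hepta-4,6-dienoic acid
Conditions: (PhSe)2, NaBH4, DMF, 100 °C; then 1 M HCl, 0 °C
Reagents that add atoms: diphenyl diselenide, c1ccccc1[Se][Se]c1ccccc1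
Why: SN2 attack of the soft selenolate at the O–CH2 carbon of the lactone (alkyl–oxygen cleavage) differentiates the two arms on C1, one becoming the acetic acid arm (C11–C12) and the other the selenide precursor of C2=C3, without touching the stereocenter.

**Step 5**
Reactants: 7 seleno acid
Product: 8 tert-butyl (3R,4E)-6-({[tert-butyl(dimethyl)silyl]oxy}methyl)-3-[2-(phenylselanyl)ethyl]hepta-4,6-dienoate
Conditions: t-BuOC(=NH)CCl3, CH2Cl2/cyclohexane, 20 °C
Reagents that add atoms: tert-butyl 2,2,2-trichloroacetimidate, CC(C)(C)OC(=N)C(Cl)(Cl)Cl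
Why: Self-catalysed O-alkylation of the carboxylic acid by the trichloroacetimidate gives the hindered tert-butyl ester, chosen because it should resist methoxide (step 8) and the Kulinkovich reagent (step 9); the stereocenter is untouched.

**Step 6**
Reactants: 8 seleno ester
Product: 10 tert-butyl (3R,4E)-6-({[tert-butyl(dimethyl)silyl]oxy}methyl)-3-ethenylhepta-4,6-dienoate, via selenoxide 9 (not isolated)
Conditions: 30% H2O2, pyridine, CH2Cl2, 0 → 20 °C
Reagents that add atoms: none
Why: Oxidation to the selenoxide and its syn-elimination unveil the C2=C3 vinyl group under near-neutral conditions that should not isomerise the skipped triene or the doubly allylic C1–H.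

**Step 7**
Reactants: 10 triene ester; 11 2,2,2-trifluoroethyl prop-2-enoate
Product: 12 2,2,2-trifluoroethyl (1R,2S)-2-[(3R)-1-tert-butoxy-1-oxopent-4-en-3-yl]-4-({[tert-butyl(dimethyl)silyl]oxy}methyl)cyclohex-3-ene-1-carboxylate
Conditions: (S)-o-tolyl-CBS-oxazaborolidine·HNTf2 (20 mol %), CH2Cl2, −78 → −40 °C
Reagents that add atoms: none
Why: Catalytic enantioselective Diels–Alder reaction in which the directing effects of the C8a and C7 substituents of the diene reinforce each other to give one regioisomer, and endo attack on the Si face of the α-carbon of the oxazaborolidinium-bound acrylate (the catalyst enantiomer being the one that exposes this face) sets C8a under catalyst control, with C4a provisionally cis to it.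

**Step 8**
Reactants: 12 cis trifluoroethyl ester
Product: 14 methyl (1S,2S)-2-[(3R)-1-tert-butoxy-1-oxopent-4-en-3-yl]-4-({[tert-butyl(dimethyl)silyl]oxy}methyl)cyclohex-3-ene-1-carboxylate, via cis methyl ester 13 (not isolated)
Conditions: NaOMe (0.5 equiv), MeOH, 50 °C
Reagents that add atoms: methanol, CO
Why: Methoxide transesterification of the activated trifluoroethyl ester, then enolate equilibration at C4a (the only epimerisable center), should give the thermodynamically favoured trans-diequatorial cyclohexene and so fix the trans ring fusion of the future decalin.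

**Step 9**
Reactants: 14 trans methyl ester
Product: 15 fused cyclopropanol (tert-butyl acetate arm on C1; bicyclo[3.1.0]hexan-1-ol unit with carbinol C4, bridgehead C2 and methylene C3, trans-fused to ring B through C4a–C8a)
Conditions: Ti(OiPr)4 (0.5 equiv, turns over), c-C5H9MgCl (4 equiv, slow addition), THF, 20 °C; then aq. NH4Cl
Reagents that add atoms: none
Why: Intramolecular Kulinkovich reaction (ligand exchange of the cyclopentene titanacyclopropane with the monosubstituted vinyl group, then insertion of the methyl ester) forms C4–C2 and C4–C3, while the tert-butyl ester, the silyl ether and the trisubstituted alkene are poor partners, and either cyclopropanol diastereomer is acceptable because C2 and C4 are reset in step 10.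

**Step 10**
Reactants: 15 fused cyclopropanol
Product: 17 tert-butyl 2-[(1S,2S,4aS,8aR)-7-({[tert-butyl(dimethyl)silyl]oxy}methyl)-2-hydroxy-4-oxo-1,2,3,4,4a,5,6,8a-octahydronaphthalen-1-yl]acetate, via hydroperoxide 16 (not isolated)
Conditions: Mn(acac)3 (10 mol %), O2 (1 atm), benzene, 20 °C; then PPh3, 0 °C
Reagents that add atoms: dioxygen, O=O
Why: Trivalent manganese oxidises the cyclopropanol O–H to an oxygen-centred radical whose β-scission cleaves the C2–C4 bond shared by the three- and five-membered rings, giving the C4 carbonyl and a secondary radical at C2 of a cyclohexanone; dioxygen traps this radical, the peroxyl radical carries the chain (or is reduced by divalent manganese) to hydroperoxide 16, and PPh3 reduces it to the alcohol. The closest known reaction types are the FeCl3-mediated ring expansion of 1-siloxybicyclo[n.1.0]alkanes and the Mn(acac)2- or VO(acac)2-catalysed aerobic opening of tertiary cyclopropanols to β-hydroperoxy and β-hydroxy ketones. No ring is closed by cyclisation: ring A arises from the cyclopentane by one-carbon ring expansion, the cyclopropane methylene C3 being inserted between C2 and C4. The one new stereocenter, C2, is controlled by the adjacent C1 side chain, which is axial on the α face of the trans-fused ring, so dioxygen should add axially on the β face and give the trans-diaxial C1/C2 pattern of the target. The step needs cleavage of the internal rather than the external cyclopropane bond, which is secured by formation of a secondary instead of a primary radical and by release of the bicyclo[3.1.0] strain. C4a and C8a are not involved, so the trans ring fusion is kept, and both diastereomers of 15 converge on 17.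

**Step 11**
Reactants: 17 β-hydroxy ketone
Product: 18 tert-butyl 2-[(1S,2S,4aS,8aS)-7-({[tert-butyl(dimethyl)silyl]oxy}methyl)-2-hydroxy-4-methylidene-1,2,3,4,4a,5,6,8a-octahydronaphthalen-1-yl]acetate
Conditions: Zn, CH2Br2, TiCl4 (pre-formed reagent), THF/CH2Cl2, 0 → 20 °C
Reagents that add atoms: dibromomethane, BrCBr
Why: Lombardo–Takai methylenation with the non-basic zinc/titanium gem-dimetallic reagent converts the hindered, epimerisable, β-hydroxylated ketone into the exocyclic alkene without retro-aldol cleavage, elimination or epimerisation at C4a.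

**Step 12**
Reactants: 18 methylidene alcohol
Product: 21 tert-butyl 2-[(1R,2S,4aS,8aS)-7-({[tert-butyl(dimethyl)silyl]oxy}methyl)-2-hydroxy-4-methylidene-1,2,3,4,4a,5,6,8a-octahydronaphthalen-1-yl]prop-2-enoate, via Mannich base 19 (not isolated), via ammonium iodide 20 (not isolated)
Conditions: LDA (2.3 equiv), THF, −78 °C; CH2=NMe2 iodide, −78 → 0 °C; then MeI, MeOH, 20 °C; then DBU, CH2Cl2, 20 °C
Reagents that add atoms: Eschenmoser's salt (N,N-dimethylmethaniminium iodide), C=[N+](C)C.[I-]
Why: Dianion formation (alkoxide plus tert-butyl ester enolate), Mannich reaction with Eschenmoser's salt, N-methylation and E1cB loss of trimethylamine install the C11=C13 methylene, while C1 is not acidic and keeps its configuration and the trans-diaxial C2–OH cannot lactonise onto the ester.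

**Step 13**
Reactants: 22 methyl [(4S)-2,2-dimethyl-1,3-dioxolan-4-yl]acetate
Product: 25 methyl 2-[(4S)-2,2-dimethyl-1,3-dioxolan-4-yl]prop-2-enoate, via Mannich base 23 (not isolated), via ammonium iodide 24 (not isolated)
Conditions: LDA (1.1 equiv), THF, −78 °C; CH2=NMe2 iodide, −78 °C; then MeI, MeOH, 20 °C; then DBU, CH2Cl2, 0 °C
Reagents that add atoms: Eschenmoser's salt (N,N-dimethylmethaniminium iodide), C=[N+](C)C.[I-]
Why: The same Eschenmoser α-methylenation on the chiral-pool ester, run at −78 °C so that the lithium enolate is alkylated faster than it expels the β-alkoxide of the acetonide; the carbinol stereocenter is not involved.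

**Step 14**
Reactants: 25 methyl ester
Product: 26 2-[(4S)-2,2-dimethyl-1,3-dioxolan-4-yl]prop-2-enoic acid
Conditions: LiOH, THF/H2O, 0 °C; then 1 M KHSO4 to pH 4
Reagents that add atoms: lithium hydroxide, [Li+].[OH-]
Why: Mild saponification of the methyl ester at 0 °C followed by buffered acidification should keep the acetonide and not epimerise the allylic carbinol center.

**Step 15**
Reactants: 21 axial C2 alcohol; 26 acid (1.5 equiv)
Product: 28 tert-butyl 2-[(1R,2S,4aS,8aS)-7-({[tert-butyl(dimethyl)silyl]oxy}methyl)-2-({2-[(4S)-2,2-dimethyl-1,3-dioxolan-4-yl]prop-2-enoyl}oxy)-4-methylidene-1,2,3,4,4a,5,6,8a-octahydronaphthalen-1-yl]prop-2-enoate, via mixed anhydride 27 (not isolated)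
Conditions: 2,4,6-trichlorobenzoyl chloride, Et3N, THF, 20 °C; then 21, DMAP, toluene, 20 → 40 °C
Reagents that add atoms: none
Why: Yamaguchi esterification, in which DMAP attacks the less hindered acryloyl carbonyl of the mixed anhydride and transfers the acyl group to the hindered axial C2 hydroxyl, with retention at C2 because its C–O bond is not broken.

**Step 16**
Reactants: 28 fully protected ester
Product: 30 2-[(1R,2S,4aS,8aS)-2-{[(3S)-3,4-dihydroxy-2-methylidenebutanoyl]oxy}-7-(hydroxymethyl)-4-methylidene-1,2,3,4,4a,5,6,8a-octahydronaphthalen-1-yl]prop-2-enoic acid (CNP0460913.4), via trimethylsilyl ester 29 (not isolated)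
Conditions: TMSOTf, 2,6-lutidine, CH2Cl2, 0 °C; then AcOH/H2O/THF (4:1:1), 40 °C
Reagents that add atoms: none
Why: Silyl triflate-mediated cleavage of the tert-butyl ester (loss of isobutene to the silyl ester), followed in the same flask by aqueous acetic acid hydrolysis of the silyl ester, the TBS ether and the acetonide, should release the acid, the allylic alcohol and the diol without strong protic acid (isomerisation of the exocyclic alkene) or base (lactonisation of the dihydroxy ester).

**Compound list**
1 | 2-bromoprop-2-en-1-ol | OCC(Br)=C | starting material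
2 | [(2-bromoprop-2-en-1-yl)oxy](tert-butyl)dimethylsilane | C=C(Br)CO[Si](C)(C)C(C)(C)C | intermediate
3 | (E)-1,2-bis(4,4,5,5-tetramethyl-1,3,2-dioxaborolan-2-yl)ethene | CC1(C)OB(/C=C/B2OC(C)(C)C(C)(C)O2)OC1(C)C | starting material
4 | tert-butyl(dimethyl){[(3E)-2-methylidene-4-(4,4,5,5-tetramethyl-1,3,2-dioxaborolan-2-yl)but-3-en-1-yl]oxy}silane | C=C(CO[Si](C)(C)C(C)(C)C)/C=C/B1OC(C)(C)C(C)(C)O1 | intermediate
5 | 5,6-dihydro-2H-pyran-2-one | O=C1C=CCCO1 | starting material
6 | (4S)-4-[(1E)-3-({[tert-butyl(dimethyl)silyl]oxy}methyl)buta-1,3-dien-1-yl]oxan-2-one | O=C1C[C@H](CCO1)/C=C/C(=C)CO[Si](C)(C)C(C)(C)C | intermediate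
7 | (3R,4E)-6-({[tert-butyl(dimethyl)silyl]oxy}methyl)-3-[2-(phenylselanyl)ethyl]hepta-4,6-dienoic acid | OC(=O)C[C@H](CC[Se]c1ccccc1)/C=C/C(=C)CO[Si](C)(C)C(C)(C)C | intermediate
8 | tert-butyl (3R,4E)-6-({[tert-butyl(dimethyl)silyl]oxy}methyl)-3-[2-(phenylselanyl)ethyl]hepta-4,6-dienoate | CC(C)(C)OC(=O)C[C@H](CC[Se]c1ccccc1)/C=C/C(=C)CO[Si](C)(C)C(C)(C)C | intermediate
9 | selenoxide of 8 (Se=O, both configurations at selenium) | CC(C)(C)OC(=O)C[C@H](CC[Se](=O)c1ccccc1)/C=C/C(=C)CO[Si](C)(C)C(C)(C)C | intermediate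
10 | tert-butyl (3R,4E)-6-({[tert-butyl(dimethyl)silyl]oxy}methyl)-3-ethenylhepta-4,6-dienoate | CC(C)(C)OC(=O)C[C@H](C=C)/C=C/C(=C)CO[Si](C)(C)C(C)(C)C | intermediate
11 | 2,2,2-trifluoroethyl prop-2-enoate | C=CC(=O)OCC(F)(F)F | starting material
12 | 2,2,2-trifluoroethyl (1R,2S)-2-[(3R)-1-tert-butoxy-1-oxopent-4-en-3-yl]-4-({[tert-butyl(dimethyl)silyl]oxy}methyl)cyclohex-3-ene-1-carboxylate (cis) | CC(C)(C)OC(=O)C[C@H](C=C)[C@H]1C=C(CO[Si](C)(C)C(C)(C)C)CC[C@H]1C(=O)OCC(F)(F)F | intermediate
13 | methyl (1R,2S)-2-[(3R)-1-tert-butoxy-1-oxopent-4-en-3-yl]-4-({[tert-butyl(dimethyl)silyl]oxy}methyl)cyclohex-3-ene-1-carboxylate (cis) | CC(C)(C)OC(=O)C[C@H](C=C)[C@H]1C=C(CO[Si](C)(C)C(C)(C)C)CC[C@H]1C(=O)OC | intermediate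
14 | methyl (1S,2S)-2-[(3R)-1-tert-butoxy-1-oxopent-4-en-3-yl]-4-({[tert-butyl(dimethyl)silyl]oxy}methyl)cyclohex-3-ene-1-carboxylate (trans) | CC(C)(C)OC(=O)C[C@H](C=C)[C@H]1C=C(CO[Si](C)(C)C(C)(C)C)CC[C@@H]1C(=O)OC | intermediate
15 | fused cyclopropanol: tert-butyl acetate arm on C1 (α); bicyclo[3.1.0]hexan-1-ol (carbinol C4, OH α; bridgehead C2, H α; methylene C3 β) trans-fused to ring B (H-4a α, H-8a β); CH2OTBS on C7; drawn as the expected major diastereomer, the other one converges in step 10 | CC(C)(C)OC(=O)C[C@H]1[C@H]2C=C(CO[Si](C)(C)C(C)(C)C)CC[C@@H]2[C@]3(O)C[C@H]13 | intermediate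
16 | tert-butyl 2-[(1S,2S,4aS,8aR)-7-({[tert-butyl(dimethyl)silyl]oxy}methyl)-2-hydroperoxy-4-oxo-1,2,3,4,4a,5,6,8a-octahydronaphthalen-1-yl]acetate | CC(C)(C)OC(=O)C[C@H]1[C@H]2C=C(CO[Si](C)(C)C(C)(C)C)CC[C@@H]2C(=O)C[C@@H]1OO | intermediate
17 | tert-butyl 2-[(1S,2S,4aS,8aR)-7-({[tert-butyl(dimethyl)silyl]oxy}methyl)-2-hydroxy-4-oxo-1,2,3,4,4a,5,6,8a-octahydronaphthalen-1-yl]acetate | CC(C)(C)OC(=O)C[C@H]1[C@H]2C=C(CO[Si](C)(C)C(C)(C)C)CC[C@@H]2C(=O)C[C@@H]1O | intermediate
18 | tert-butyl 2-[(1S,2S,4aS,8aS)-7-({[tert-butyl(dimethyl)silyl]oxy}methyl)-2-hydroxy-4-methylidene-1,2,3,4,4a,5,6,8a-octahydronaphthalen-1-yl]acetate | CC(C)(C)OC(=O)C[C@H]1[C@H]2C=C(CO[Si](C)(C)C(C)(C)C)CC[C@@H]2C(=C)C[C@@H]1O | intermediate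
19 | Mannich base: 18 carrying CH2NMe2 on the ester α-carbon (both epimers there) | CC(C)(C)OC(=O)C(CN(C)C)[C@H]1[C@H]2C=C(CO[Si](C)(C)C(C)(C)C)CC[C@@H]2C(=C)C[C@@H]1O | intermediate
20 | trimethylammonium iodide of 19 | CC(C)(C)OC(=O)C(C[N+](C)(C)C)[C@H]1[C@H]2C=C(CO[Si](C)(C)C(C)(C)C)CC[C@@H]2C(=C)C[C@@H]1O.[I-] | intermediate
21 | tert-butyl 2-[(1R,2S,4aS,8aS)-7-({[tert-butyl(dimethyl)silyl]oxy}methyl)-2-hydroxy-4-methylidene-1,2,3,4,4a,5,6,8a-octahydronaphthalen-1-yl]prop-2-enoate | CC(C)(C)OC(=O)C(=C)[C@H]1[C@H]2C=C(CO[Si](C)(C)C(C)(C)C)CC[C@@H]2C(=C)C[C@@H]1O | intermediate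
22 | methyl [(4S)-2,2-dimethyl-1,3-dioxolan-4-yl]acetate | COC(=O)C[C@H]1COC(C)(C)O1 | starting material
23 | Mannich base: 22 carrying CH2NMe2 on the α-carbon (both epimers there) | COC(=O)C(CN(C)C)[C@H]1COC(C)(C)O1 | intermediate
24 | trimethylammonium iodide of 23 | COC(=O)C(C[N+](C)(C)C)[C@H]1COC(C)(C)O1.[I-] | intermediate
25 | methyl 2-[(4S)-2,2-dimethyl-1,3-dioxolan-4-yl]prop-2-enoate | COC(=O)C(=C)[C@H]1COC(C)(C)O1 | intermediate
26 | 2-[(4S)-2,2-dimethyl-1,3-dioxolan-4-yl]prop-2-enoic acid | OC(=O)C(=C)[C@H]1COC(C)(C)O1 | intermediate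
27 | mixed anhydride of 26 with 2,4,6-trichlorobenzoic acid | O=C(OC(=O)c1c(Cl)cc(Cl)cc1Cl)C(=C)[C@H]2COC(C)(C)O2 | intermediate
28 | tert-butyl 2-[(1R,2S,4aS,8aS)-7-({[tert-butyl(dimethyl)silyl]oxy}methyl)-2-({2-[(4S)-2,2-dimethyl-1,3-dioxolan-4-yl]prop-2-enoyl}oxy)-4-methylidene-1,2,3,4,4a,5,6,8a-octahydronaphthalen-1-yl]prop-2-enoate | CC(C)(C)OC(=O)C(=C)[C@H]1[C@H]2C=C(CO[Si](C)(C)C(C)(C)C)CC[C@@H]2C(=C)C[C@@H]1OC(=O)C(=C)[C@H]3COC(C)(C)O3 | intermediate
29 | trimethylsilyl ester corresponding to 28 (tert-butyl replaced by SiMe3) | C[Si](C)(C)OC(=O)C(=C)[C@H]1[C@H]2C=C(CO[Si](C)(C)C(C)(C)C)CC[C@@H]2C(=C)C[C@@H]1OC(=O)C(=C)[C@H]3COC(C)(C)O3 | intermediate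
30 | 2-[(1R,2S,4aS,8aS)-2-{[(3S)-3,4-dihydroxy-2-methylidenebutanoyl]oxy}-7-(hydroxymethyl)-4-methylidene-1,2,3,4,4a,5,6,8a-octahydronaphthalen-1-yl]prop-2-enoic acid | C=C(C(=O)O)[C@H]1[C@H]2C=C(CO)CC[C@@H]2C(=C)C[C@@H]1OC(=O)C(=C)[C@H](O)CO | target

**Step count and risks**
Total step count: 16 (main line steps 1–12, 15 and 16; side-chain branch steps 13 and 14).
Longest linear sequence: 14 steps (from 1 through steps 1–12, 15 and 16).

Steps most likely to fail:

1. Step 10 (key step). What may go wrong: cleavage of the external instead of the internal cyclopropane bond, over-oxidation of the β-hydroperoxy ketone to the 1,3-diketone, retro-aldol loss during reduction, or poor facial selectivity in the capture of the C2 radical by dioxygen. Fallback, setting out from 15 and returning at 17: oxidative ring expansion with FeCl3 and pyridine in DMF at 0 °C should give the ring-expanded β-chloro ketone F1; NaOAc in MeOH at 50 °C eliminates HCl to the ring-A enone F2; copper-catalysed conjugate borylation (CuCl, NaOtBu, DPEphos, B2pin2, MeOH, THF) should deliver boron to C2 axially on the β face, anti to the C1 side chain, giving the β-boryl ketone F3; NaBO3·4H2O in THF/H2O oxidises the C–B bond with retention to 17.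

2. Step 9. What may go wrong: slow ligand exchange or slow ester insertion because the five-membered ring must close trans onto ring B, competing attack of the Grignard or titanium reagent on the tert-butyl ester, or simple reduction of the ester. Fallback, setting out from 14 and returning at 15: the Tebbe reagent Cp2Ti(CH2)(Cl)AlMe2 (excess, THF, 20 → 65 °C) methylenates the methyl ester and closes the five-membered ring by carbonyl–olefin metathesis with the vinyl group to the cyclic methyl enol ether F4; oxalic acid on wet silica gel hydrolyses it to the trans-hydrindanone F5; LDA and Me3SiCl in THF at −78 °C give the kinetic enol silane F6 towards C2; Et2Zn and CH2I2 (Furukawa-modified Simmons–Smith reaction) cyclopropanate the electron-rich enol ether to the siloxycyclopropane F7; K2CO3 in MeOH removes the silyl group to give 15.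

3. Step 7. What may go wrong: poor facial or endo selectivity, or catalyst sequestration by the Lewis-basic ester and silyl ether of the functionalised diene, leading to the wrong configuration at C8a. Fallback, setting out from 10 and returning at 14: auxiliary-controlled Diels–Alder reaction with commercial (4S)-4-benzyl-3-(prop-2-enoyl)-1,3-oxazolidin-2-one and Et2AlCl in CH2Cl2 at −78 °C, in which the chelated s-cis imide is attacked endo on the Si face of its α-carbon anti to the benzyl group, gives the cis imide F8; NaOMe in MeOH then cleaves the auxiliary and equilibrates C4a, giving 14 (through 13).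

**Further compounds**
F1 | step 10 | β-chloro ketone: 17 with chlorine in place of the C2 hydroxyl | CC(C)(C)OC(=O)C[C@H]1[C@H]2C=C(CO[Si](C)(C)C(C)(C)C)CC[C@@H]2C(=O)C[C@@H]1Cl
F2 | step 10 | ring-A enone (C4 ketone, C2=C3 alkene) | CC(C)(C)OC(=O)C[C@H]1[C@H]2C=C(CO[Si](C)(C)C(C)(C)C)CC[C@@H]2C(=O)C=C1
F3 | step 10 | β-boryl ketone: 17 with a pinacolboryl group in place of the C2 hydroxyl | CC(C)(C)OC(=O)C[C@H]1[C@H]2C=C(CO[Si](C)(C)C(C)(C)C)CC[C@@H]2C(=O)C[C@@H]1B3OC(C)(C)C(C)(C)O3
F4 | step 9 | cyclic methyl enol ether (five-membered ring C4–C4a–C8a–C1–C2, C4(OMe)=C2) | CC(C)(C)OC(=O)C[C@H]1[C@H]2C=C(CO[Si](C)(C)C(C)(C)C)CC[C@@H]2C(OC)=C1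
F5 | step 9 | trans-hydrindanone (C4 ketone, C2 methylene) | CC(C)(C)OC(=O)C[C@H]1[C@H]2C=C(CO[Si](C)(C)C(C)(C)C)CC[C@@H]2C(=O)C1
F6 | step 9 | trimethylsilyl enol ether of F5 (C4(OSiMe3)=C2) | CC(C)(C)OC(=O)C[C@H]1[C@H]2C=C(CO[Si](C)(C)C(C)(C)C)CC[C@@H]2C(O[Si](C)(C)C)=C1
F7 | step 9 | trimethylsilyl ether of cyclopropanol 15 | CC(C)(C)OC(=O)C[C@H]1[C@H]2C=C(CO[Si](C)(C)C(C)(C)C)CC[C@@H]2[C@]3(O[Si](C)(C)C)C[C@H]13
F8 | step 7 | cis Diels–Alder imide: 12 with the (4S)-4-benzyl-2-oxo-1,3-oxazolidin-3-yl group in place of the trifluoroethoxy group | CC(C)(C)OC(=O)C[C@H](C=C)[C@H]1C=C(CO[Si](C)(C)C(C)(C)C)CC[C@H]1C(=O)N2[C@@H](Cc3ccccc3)COC2=O
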